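## Structural features

The target (25) is a monocyclic sesterterpenoid methyl ester: a 14-membered carbocycle carrying a 6-methylhepta-1,5-dien-2-yl chain on its only stereocentre and a CO2Me group on one ring alkene. For the discussion the ring is numbered from the stereocentre C-1 through the ester-bearing alkene, so the ring alkenes are C-3=C-4(CO2Me), C-7=C-8(CH3) and C-11=C-12(CH3). These three trisubstituted alkenes stand in 1,5-relationships, each pair separated by two CH2 groups, and the ring has no heteroatom handle. C-3=C-4 is E by the sequence rule but has the ring carbons C-2 and C-5 cis; C-7=C-8 is Z; C-11=C-12 is E. C-1 (R) is flanked by two ring methylenes (C-2, C-14) and the 1,1-disubstituted exocyclic alkene, so its chirality rests only on the difference between the two ring arms; it is allylic, remote from every polar group and cannot be repaired by equilibration. Fragile points are the enoate (Michael acceptor, geometry), the Z alkene and the acid-sensitive 1,5-polyene with its exo-methylene. The real difficulty is closing the carbocycle while fixing the enoate geometry and leaving C-1 untouched. The key step exploits the segment C-2H2–C-3H=C-4(CO2Me)–C-5H2: with C-2 and C-5 cis it is a cis-cycloalkenyl ester between two methylenes, the retron of a vinyl anion at C-4 made from a methyl ketone (C-4 carbonyl, C-3 methyl), and C-3 to C-13 with both methyl-bearing alkenes then coincide with nerylacetone.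

## Logic of the disconnections

**25 ⇒ 21.** Three bonds are cut together: C-4–CO2Me, the ring bond C-2–C-3, and formally the C-3=C-4 π bond, which goes back to the C=N bond of a ketone hydrazone. In one sentence, the route is a one-flask ring-closing alkylation, Shapiro elimination and methoxycarbonylation of the open-chain bromo sulfonylhydrazone 21. The cut is made here because C-4 is then the carbonyl carbon and C-3 the methyl group of a methyl ketone, so ring, alkene position, alkene geometry and ester all come from one hydrazone. The gain is the step from a 14-membered trienoate to an acyclic chain whose only stereochemical elements are C-1 and two alkenes. The demand is that the carbanion forms only at C-3, closes the ring before it eliminates, and that vinyl anion 24 forms with C-2 and C-5 cis.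

**21 ⇒ 20 ⇒ 19 ⇒ 18 ⇒ 17.** Only heteroatom bonds are cut: C=N back to C=O, C-2–Br back to C-2–O, then the ether and the ketal. The ketone and the C-2 leaving group must stay masked while the C-13–C-14 bond is made with an organomagnesium reagent. There is no skeletal gain; the two chain ends simply become orthogonal. The demand is mild conditions that leave the 1,5-polyene and C-1 alone.

**17 ⇒ 15 + 4.** The single bond C-13–C-14 is cut, between an allylic carbon and the methylene next to C-1. This divides the chain into the terpenoid part C-3 to C-13 and a three-carbon chiral unit with the side chain; C-13 is the one carbon of the terpenoid part that can be oxidised selectively. The gain is two fragments of similar size and a convergent route. The demand is substitution at C-13 without allylic transposition and with retention of the E alkene.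

**4 ⇒ 3 ⇒ 2 ⇒ 1.** No carbon–carbon bond is cut: C-13–Br goes back to C-13–OH and then to a C–H bond of the (E)-methyl group at the isopropylidene end of 1. The reason is that 1 already holds C-3 to C-13, the Z alkene at C-7 and the C-4 carbonyl. The gain is eleven ring carbons and two ring alkenes from one commercial ketone. The demand is oxidation at the terminal alkene only, and at its E methyl group.

**15 ⇒ 14 ⇒ 13 ⇒ 11.** The C-1–C-2 bond is cut, and C-14–I is traced back to an acyl carbon. Because C-1 lies between two methylenes it can be made as the alpha carbon of an acyl unit: C-14 is the acyl carbon, C-2 comes from a one-carbon electrophile, and the auxiliary decides the configuration. The gain is that the stereocentre is reduced to an achiral β,γ-unsaturated acyl group. The demand is alpha- not gamma-alkylation of a dienolate, no migration of the exo-methylene into conjugation, and the facial selectivity that gives 13.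

**11 ⇒ 8 + 9, then 8 ⇒ 5 + 6.** The N-acyl bond is cut, then the bond between the alkene carbon of the side chain and its CH2CH2 neighbour. 8 is the ring-opened form of 6 in which the vinylic C–O bond is replaced by a C–C bond to the 4-methylpent-3-enyl group of 5, which delivers the whole side chain with its exo-methylene in place. The gain is three commercial compounds. The demand is coupling at the vinylic C–O bond of 6 and no conjugation of the β,γ-alkene.

## Other disconnections considered

**Alternative 1:** Cut C-3=C-4 and close the ring by intramolecular Horner–Wadsworth–Emmons olefination of the aldehyde phosphonate A1. This is the plan that comes to mind first.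
- The alpha-branched phosphonoacetate needs the C-5 carbon, which the neryl skeleton lacks, so a one-carbon homologation at the allylic C-6 is required.
- A macrocyclic olefination with an alpha-substituted phosphonate has no kinetic bias for the ring-cis enoate and leans on thermodynamics.
- The chosen plan takes C-3, C-4 and C-5 from the ketone of 1 and sets the geometry by the syn-dianion mechanism, in fewer steps.

**Alternative 2:** Cut C-5–C-6 with simultaneous formation of C-3=C-4. The allylic sulfone carbanion of A2 adds to its own Morita–Baylis–Hillman acetate and expels acetate to give the macrocyclic sulfone A3; reductive desulfonylation follows.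
- The closure is stereoconvergent (both C-3 epimers give the E enoate) and uses a soft carbanion.
- It needs a longer linear sequence to A2 (conjugate alkenylation, aldehyde, Baylis–Hillman reaction, acetate).
- The last step must remove an allylic sulfone next to a Z alkene without reducing the Michael acceptor or moving the alkene; the chosen plan ends in the target itself.

**Alternative 3:** Cut the exocyclic bond from C-1 to the side chain last. A rhodium/BINAP-catalysed conjugate addition of a side-chain alkenyl nucleophile to the achiral macrocyclic enone A4 gives ketone A5.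
- The macrocycle stays achiral until the end and C-1 is set by the catalyst.
- A5 has its carbonyl at C-3 between two methylenes (C-2 and C-4); converting it to C-3H=C-4(CO2Me) needs a carboxylation at C-4 against C-2 with no inherent control, then a deoxygenative transposition.
- A4 itself still needs a macrocyclisation; the chosen plan has the ketone on C-4 from the start.

Key step: step 14

Assumption: commercial nerylacetone (1) is taken as the single (5Z) isomer; C-1 of 25 is R as drawn in the given SMILES.

## Steps

Step 1
Reactants: 1 nerylacetone, (5Z)-6,10-dimethylundeca-5,9-dien-2-one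
Product: 2 2-[(3Z)-4,8-dimethylnona-3,7-dien-1-yl]-2-methyl-1,3-dioxolane
Conditions: HOCH2CH2OH, PPTS (cat.), benzene, reflux, Dean–Stark
Reagents that add atoms: ethylene glycol, OCCO
Why: Acid-catalysed ketalisation; the weak acid PPTS should leave the Z alkene and the isopropylidene end untouched, and the dioxolane masks the ketone for the organomagnesium coupling of step 9.

Step 2
Reactants: 2 2-[(3Z)-4,8-dimethylnona-3,7-dien-1-yl]-2-methyl-1,3-dioxolane
Product: 3 (2E,6Z)-2,6-dimethyl-9-(2-methyl-1,3-dioxolan-2-yl)nona-2,6-dien-1-ol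
Conditions: SeO2 (cat.), t-BuOOH, CH2Cl2, 0 °C → rt
Reagents that add atoms: tert-butyl hydroperoxide, CC(C)(C)OO
Why: Riley allylic oxidation (ene reaction, then [2,3]-sigmatropic shift of the allylseleninic acid) at the most electron-rich and least hindered alkene, the isopropylidene end, on its (E)-methyl group; the E geometry of C-11=C-12 follows from the chair-like [2,3] shift.

Step 3
Reactants: 3 (2E,6Z)-2,6-dimethyl-9-(2-methyl-1,3-dioxolan-2-yl)nona-2,6-dien-1-ol
Product: 4 2-[(3Z,7E)-9-bromo-4,8-dimethylnona-3,7-dien-1-yl]-2-methyl-1,3-dioxolane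
Conditions: CBr4, PPh3, 2,6-lutidine, CH2Cl2, −20 °C
Reagents that add atoms: carbon tetrabromide, BrC(Br)(Br)Br
Why: Appel bromination; SN2 displacement of the alkoxyphosphonium ion at the primary allylic carbon keeps the E alkene and avoids transposition, and the base protects the ketal.

Step 4
Reactants: 5 5-bromo-2-methylpent-2-ene; 6 diketene (4-methylideneoxetan-2-one)
Product: 8 7-methyl-3-methylideneoct-6-enoic acid, via (4-methylpent-3-en-1-yl)magnesium bromide 7 (not isolated)
Conditions: Mg, THF, 40 °C; then 6, NiCl2 (5 mol%), THF, −20 °C → rt; aq. HCl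
Reagents that add atoms: none
Why: Nickel-catalysed Kumada-type coupling at the vinylic C–O bond of the enol lactone (oxidative addition to zerovalent nickel, transmetalation, reductive elimination) opens diketene to the magnesium salt of the 3-methylidene acid; the carboxylate salt should keep the β,γ-alkene from moving into conjugation.

Step 5
Reactants: 8 7-methyl-3-methylideneoct-6-enoic acid; 9 (4R)-4-benzyl-1,3-oxazolidin-2-one
Product: 11 (4R)-4-benzyl-3-(7-methyl-3-methylideneoct-6-enoyl)-1,3-oxazolidin-2-one, via mixed pivalic anhydride 10 (not isolated)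
Conditions: t-BuCOCl, Et3N, THF, −20 °C; then 9, LiCl, −20 °C → rt
Reagents that add atoms: none
Why: N-Acylation of the oxazolidinone through the mixed anhydride; the low temperature and the mild LiCl/Et3N activation should avoid ketene formation and conjugation of the exo-methylene.

Step 6
Reactants: 11 (4R)-4-benzyl-3-(7-methyl-3-methylideneoct-6-enoyl)-1,3-oxazolidin-2-one
Product: 13 (4R)-4-benzyl-3-[(2S)-2-{[(4-methoxyphenyl)methoxy]methyl}-7-methyl-3-methylideneoct-6-enoyl]-1,3-oxazolidin-2-one, via sodium Z-enolate 12 (not isolated)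
Conditions: NaN(SiMe3)2, THF, −78 °C; then 4-MeOC6H4CH2OCH2Cl, −78 → −40 °C
Reagents that add atoms: 4-methoxybenzyl chloromethyl ether, COc1ccc(COCCl)cc1
Why: Oxazolidinone-auxiliary enolate alkylation (Evans alkylation): the chelated Z-enolate is attacked anti to the benzyl group, which sets C-1 in the sense needed for 25. The cross-conjugated dienolate should react at its alpha carbon with the reactive chloromethyl ether at low temperature.

Step 7
Reactants: 13 (4R)-4-benzyl-3-[(2S)-2-{[(4-methoxyphenyl)methoxy]methyl}-7-methyl-3-methylideneoct-6-enoyl]-1,3-oxazolidin-2-one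
Product: 14 (2R)-2-{[(4-methoxyphenyl)methoxy]methyl}-7-methyl-3-methylideneoct-6-en-1-ol
Conditions: LiBH4, MeOH (1 equiv), Et2O, 0 °C
Reagents that add atoms: none
Why: Reductive cleavage of the imide to the primary alcohol (future C-14) under non-basic conditions, so the allylic alpha stereocentre should not epimerise; the auxiliary is recovered.

Step 8
Reactants: 14 (2R)-2-{[(4-methoxyphenyl)methoxy]methyl}-7-methyl-3-methylideneoct-6-en-1-ol
Product: 15 1-({[(2S)-2-(iodomethyl)-7-methyl-3-methylideneoct-6-en-1-yl]oxy}methyl)-4-methoxybenzene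
Conditions: I2, PPh3, imidazole, CH2Cl2, 0 °C
Reagents that add atoms: iodine, II
Why: Appel-type iodination of a primary alcohol by SN2 displacement; C-1 is not involved.

Step 9
Reactants: 15 1-({[(2S)-2-(iodomethyl)-7-methyl-3-methylideneoct-6-en-1-yl]oxy}methyl)-4-methoxybenzene; 4 2-[(3Z,7E)-9-bromo-4,8-dimethylnona-3,7-dien-1-yl]-2-methyl-1,3-dioxolane
Product: 17 2-[(3Z,7E,11S)-11-{[(4-methoxyphenyl)methoxy]methyl}-4,8,16-trimethyl-12-methylideneheptadeca-3,7,15-trien-1-yl]-2-methyl-1,3-dioxolane, via alkylmagnesium iodide 16 (not isolated)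
Conditions: Mg, THF, rt; then 4, Li2CuCl4 (3 mol%), THF, −78 → 0 °C
Reagents that add atoms: none
Why: Copper-catalysed cross-coupling of a primary Grignard reagent with a primary allylic bromide; the cuprate should substitute at C-13 (SN2) with retention of the E alkene, forming the C-13–C-14 bond. The gamma-alkoxy and homoallylic Grignard reagent has no fast elimination or cyclisation path.

Step 10
Reactants: 17 2-[(3Z,7E,11S)-11-{[(4-methoxyphenyl)methoxy]methyl}-4,8,16-trimethyl-12-methylideneheptadeca-3,7,15-trien-1-yl]-2-methyl-1,3-dioxolane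
Product: 18 (5Z,9E,13S)-13-{[(4-methoxyphenyl)methoxy]methyl}-6,10,18-trimethyl-14-methylidenenonadeca-5,9,17-trien-2-one
Conditions: PPTS, acetone/H2O, 50 °C
Reagents that add atoms: water, O
Why: Mild acid-catalysed ketal hydrolysis; PPTS should not isomerise the 1,5-polyene or cleave the benzylic ether.

Step 11
Reactants: 18 (5Z,9E,13S)-13-{[(4-methoxyphenyl)methoxy]methyl}-6,10,18-trimethyl-14-methylidenenonadeca-5,9,17-trien-2-one
Product: 19 (5Z,9E,13S)-13-(hydroxymethyl)-6,10,18-trimethyl-14-methylidenenonadeca-5,9,17-trien-2-one
Conditions: DDQ, CH2Cl2/pH 7 buffer, 0 °C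
Reagents that add atoms: none
Why: Oxidative cleavage of the 4-methoxybenzyl ether by hydride abstraction from the electron-rich benzylic position; the unactivated alkenes and the ketone should be left alone at 0 °C.

Step 12
Reactants: 19 (5Z,9E,13S)-13-(hydroxymethyl)-6,10,18-trimethyl-14-methylidenenonadeca-5,9,17-trien-2-one
Product: 20 (5Z,9E,13S)-13-(bromomethyl)-6,10,18-trimethyl-14-methylidenenonadeca-5,9,17-trien-2-one
Conditions: CBr4, PPh3, 2,6-lutidine, CH2Cl2, 0 °C
Reagents that add atoms: carbon tetrabromide, BrC(Br)(Br)Br
Why: Appel bromination of the primary alcohol at C-2 under neutral conditions; a bromide is chosen over an iodide because it resists halogen–lithium exchange in step 14.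

Step 13
Reactants: 20 (5Z,9E,13S)-13-(bromomethyl)-6,10,18-trimethyl-14-methylidenenonadeca-5,9,17-trien-2-one
Product: 21 N'-[(2E,5Z,9E,13S)-13-(bromomethyl)-6,10,18-trimethyl-14-methylidenenonadeca-5,9,17-trien-2-ylidene]-2,4,6-tri(propan-2-yl)benzenesulfonohydrazide
Conditions: 2,4,6-(i-Pr)3C6H2SO2NHNH2, THF/MeOH, rt
Reagents that add atoms: 2,4,6-triisopropylbenzenesulfonohydrazide, CC(C)c1cc(C(C)C)c(S(=O)(=O)NN)c(C(C)C)c1
Why: Condensation of the methyl ketone with the sulfonylhydrazide; the E hydrazone (N–N bond syn to the C-3 methyl group) should be favoured on steric grounds. Condensation at the ketone is much faster than N-alkylation by the primary bromide.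

Step 14
Reactants: 21 N'-[(2E,5Z,9E,13S)-13-(bromomethyl)-6,10,18-trimethyl-14-methylidenenonadeca-5,9,17-trien-2-ylidene]-2,4,6-tri(propan-2-yl)benzenesulfonohydrazide
Product: 25 methyl (1E,4Z,8E,12R)-5,9-dimethyl-12-(6-methylhepta-1,5-dien-2-yl)cyclotetradeca-1(14),4,8-triene-1-carboxylate (CNP0163659.1), via dilithio hydrazone dianion 22 (not isolated), via macrocyclic lithium hydrazonide 23 (not isolated), via ring vinyllithium 24 (not isolated)
Conditions: n-BuLi (2.1 equiv), THF (0.002 M), −78 → −30 °C; n-BuLi (2 equiv), −78 → 0 °C; ClCO2Me, −78 °C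
Reagents that add atoms: methyl chloroformate, COC(Cl)=O
Why: Proposed new method: the closest known reaction type is the one-flask alkylation, Shapiro elimination and electrophilic trapping of methyl ketone arenesulfonylhydrazones, run here intramolecularly so that the alkylation closes the ring. Two equivalents of n-BuLi remove the N–H proton and, syn to the sulfonamide nitrogen and at the kinetically most acidic site, one proton of the C-3 methyl group to give dianion 22; its carbanion displaces the primary bromide at C-2 by SN2 under high dilution (a 14-membered exo-tet closure) to give 23. Because the C=N geometry is kept, the next equivalent of base again deprotonates syn, now at the ring methylene C-3, and loss of arenesulfinate and N2 gives vinyllithium 24 as the C-3=C-4 isomer only. The vinyl anion forms with its C-3 substituent (C-2) anti to the departing nitrogen and therefore cis to C-5, the usual kinetic outcome of the Shapiro reaction and here the cis-cycloalkene arrangement of the ring. Acylation of the configurationally stable vinyllithium with ClCO2Me proceeds with retention and puts the ester trans to C-2, which is the E enoate of 25. No new stereocentre is formed, and C-1 is not acidic and is untouched. The selectivities needed are C- over N-alkylation and substitution over E2 at the beta-branched bromide (the soft, very nucleophilic aza-allyl carbanion at low temperature), cyclisation over oligomerisation (dilution; two trisubstituted alkenes shorten the effective chain) and deprotonation over bromine–lithium exchange (n-BuLi at −78 °C with a primary bromide).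

## Compound list

1 | nerylacetone, (5Z)-6,10-dimethylundeca-5,9-dien-2-one | CC(=O)CC/C=C(/C)CCC=C(C)C | starting material
2 | 2-[(3Z)-4,8-dimethylnona-3,7-dien-1-yl]-2-methyl-1,3-dioxolane | CC1(CC/C=C(/C)CCC=C(C)C)OCCO1 | intermediate
3 | (2E,6Z)-2,6-dimethyl-9-(2-methyl-1,3-dioxolan-2-yl)nona-2,6-dien-1-ol | CC1(CC/C=C(/C)CC/C=C(\C)CO)OCCO1 | intermediate
4 | 2-[(3Z,7E)-9-bromo-4,8-dimethylnona-3,7-dien-1-yl]-2-methyl-1,3-dioxolane | CC1(CC/C=C(/C)CC/C=C(\C)CBr)OCCO1 | intermediate
5 | 5-bromo-2-methylpent-2-ene | CC(C)=CCCBr | starting material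
6 | diketene, 4-methylideneoxetan-2-one | C=C1CC(=O)O1 | starting material
7 | (4-methylpent-3-en-1-yl)magnesium bromide | CC(C)=CCC[Mg]Br | intermediate
8 | 7-methyl-3-methylideneoct-6-enoic acid | C=C(CCC=C(C)C)CC(=O)O | intermediate
9 | (4R)-4-benzyl-1,3-oxazolidin-2-one | O=C1N[C@H](Cc2ccccc2)CO1 | starting material
10 | 2,2-dimethylpropanoic 7-methyl-3-methylideneoct-6-enoic anhydride | C=C(CCC=C(C)C)CC(=O)OC(=O)C(C)(C)C | intermediate
11 | (4R)-4-benzyl-3-(7-methyl-3-methylideneoct-6-enoyl)-1,3-oxazolidin-2-one | C=C(CCC=C(C)C)CC(=O)N1[C@H](Cc2ccccc2)COC1=O | intermediate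
12 | sodium (Z)-enolate of 11 | C=C(CCC=C(C)C)/C=C(\[O-])N1[C@H](Cc2ccccc2)COC1=O.[Na+] | intermediate
13 | (4R)-4-benzyl-3-[(2S)-2-{[(4-methoxyphenyl)methoxy]methyl}-7-methyl-3-methylideneoct-6-enoyl]-1,3-oxazolidin-2-one | C=C(CCC=C(C)C)[C@H](C(=O)N1[C@H](Cc2ccccc2)COC1=O)COCc1ccc(OC)cc1 | intermediate
14 | (2R)-2-{[(4-methoxyphenyl)methoxy]methyl}-7-methyl-3-methylideneoct-6-en-1-ol | C=C(CCC=C(C)C)[C@H](CO)COCc1ccc(OC)cc1 | intermediate
15 | 1-({[(2S)-2-(iodomethyl)-7-methyl-3-methylideneoct-6-en-1-yl]oxy}methyl)-4-methoxybenzene | C=C(CCC=C(C)C)[C@H](CI)COCc1ccc(OC)cc1 | intermediate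
16 | [(2S)-2-{[(4-methoxyphenyl)methoxy]methyl}-7-methyl-3-methylideneoct-6-en-1-yl]magnesium iodide | C=C(CCC=C(C)C)[C@H](C[Mg]I)COCc1ccc(OC)cc1 | intermediate
17 | 2-[(3Z,7E,11S)-11-{[(4-methoxyphenyl)methoxy]methyl}-4,8,16-trimethyl-12-methylideneheptadeca-3,7,15-trien-1-yl]-2-methyl-1,3-dioxolane | CC1(CC/C=C(/C)CC/C=C(\C)CC[C@H](COCc2ccc(OC)cc2)C(=C)CCC=C(C)C)OCCO1 | intermediate
18 | (5Z,9E,13S)-13-{[(4-methoxyphenyl)methoxy]methyl}-6,10,18-trimethyl-14-methylidenenonadeca-5,9,17-trien-2-one | CC(=O)CC/C=C(/C)CC/C=C(\C)CC[C@H](COCc1ccc(OC)cc1)C(=C)CCC=C(C)C | intermediate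
19 | (5Z,9E,13S)-13-(hydroxymethyl)-6,10,18-trimethyl-14-methylidenenonadeca-5,9,17-trien-2-one | CC(=O)CC/C=C(/C)CC/C=C(\C)CC[C@H](CO)C(=C)CCC=C(C)C | intermediate
20 | (5Z,9E,13S)-13-(bromomethyl)-6,10,18-trimethyl-14-methylidenenonadeca-5,9,17-trien-2-one | CC(=O)CC/C=C(/C)CC/C=C(\C)CC[C@H](CBr)C(=C)CCC=C(C)C | intermediate
21 | N'-[(2E,5Z,9E,13S)-13-(bromomethyl)-6,10,18-trimethyl-14-methylidenenonadeca-5,9,17-trien-2-ylidene]-2,4,6-tri(propan-2-yl)benzenesulfonohydrazide | C/C(=N\NS(=O)(=O)c1c(C(C)C)cc(C(C)C)cc1C(C)C)CC/C=C(/C)CC/C=C(\C)CC[C@H](CBr)C(=C)CCC=C(C)C | intermediate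
22 | dilithio dianion of 21 (lithium on the C-3 carbon and on the sulfonamide nitrogen) | [Li]C/C(=N\N([Li])S(=O)(=O)c1c(C(C)C)cc(C(C)C)cc1C(C)C)CC/C=C(/C)CC/C=C(\C)CC[C@H](CBr)C(=C)CCC=C(C)C | intermediate
23 | N-lithio 2,4,6-triisopropylbenzenesulfonylhydrazone of the 14-membered C-4 ketone (N–N bond syn to C-3, C-1 R) | C=C(CCC=C(C)C)[C@H]1CC/C(=N\N([Li])S(=O)(=O)c2c(C(C)C)cc(C(C)C)cc2C(C)C)CC/C=C(/C)CC/C=C(\C)CC1 | intermediate
24 | ring vinyllithium, 25 with lithium in place of CO2Me at C-4 | C=C(CCC=C(C)C)[C@H]1C/C=C(/[Li])CC/C=C(/C)CC/C=C(\C)CC1 | intermediate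
25 | methyl (1E,4Z,8E,12R)-5,9-dimethyl-12-(6-methylhepta-1,5-dien-2-yl)cyclotetradeca-1(14),4,8-triene-1-carboxylate (CNP0163659.1) | C=C(CCC=C(C)C)[C@H]1C/C=C(/C(=O)OC)CC/C=C(/C)CC/C=C(\C)CC1 | target

## Step count and least certain steps

Total step count: 14. Longest linear sequence: 11 steps (steps 4 to 14, from 5 and 6 to 25); the other branch (steps 1 to 3) joins at step 9.

**Step 14 (key step, proposed new method).** The most likely failure is that ring closure does not keep pace with other paths of the dianion. SN2 at a beta-branched carbon to form a 14-membered ring is slow, so E2 loss of HBr across C-1/C-2, intermolecular alkylation to oligomers, or premature elimination of the unalkylated dianion to the terminal vinyl anion can take over. A second concern is loss of regiocontrol if the hydrazone geometry is not uniform.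

The fallback closes the ring by olefin metathesis. It sets out from 17 and returns at 25.
- DDQ removes the ether to give the ketal alcohol F1.
- I2/PPh3/imidazole gives the ketal iodide F2.
- Vinylmagnesium bromide with catalytic CuI couples at the primary iodide to give the C-1 allyl compound F3, whose new CH= carbon becomes C-3.
- PPTS in wet acetone gives the methyl ketone F4.
- LiN(i-Pr)2 at −78 °C then PhNTf2 gives the kinetic 2-triflyloxy-1-alkene F5.
- Pd(OAc)2/PPh3, CO, MeOH and Et3N give the 2-substituted acrylate F6.
- Ring-closing metathesis of F6 with the second-generation Grubbs catalyst RuCl2(=CHPh)(PCy3)(H2IMes) in dilute toluene at 80 °C should give 25, with the thermodynamically preferred E enoate expected.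

**Step 2.** Oxidation may go on to the enal, or attack the allylic methylenes of the internal Z alkene, because selenium dioxide distinguishes the two trisubstituted alkenes only by sterics and electron density.

The fallback rebuilds C-12/C-13 by degradation and olefination. It sets out from 1 and returns at 3.
- NBS in aqueous THF gives the terminal bromohydrin F7.
- K2CO3 in MeOH gives the epoxide F8.
- HIO4 cleaves it to the keto aldehyde F9.
- Ph3P=C(CH3)CO2Et reacts at the aldehyde only to give the E enoate F10.
- Ethylene glycol/PPTS gives the ketal ester F11.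
- i-Bu2AlH reduces the ester to 3.

**Step 6.** The dienolate may transfer a proton and move the exo-methylene into conjugation, or alkylate at the gamma carbon, which lowers both yield and stereochemical purity.

The fallback replaces the auxiliary by desymmetrisation of a prochiral diol. It sets out from 8 and returns at 14.
- Me3SiCHN2 in MeOH gives the methyl ester F12.
- LiN(i-Pr)2 then gaseous CH2O gives the alpha-hydroxymethyl ester F13.
- LiAlH4 gives the achiral diol F14.
- Lipase-catalysed acetylation with vinyl acetate (or the complementary enzymatic hydrolysis of the diacetate, whichever gives the needed enantiomer) gives the mono-acetate F15.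
- 4-Methoxybenzyl trichloroacetimidate with catalytic camphorsulfonic acid gives the ether acetate F16.
- K2CO3 in MeOH gives 14.

**Step 9.** Homocoupling during Grignard formation, and attack of the organocopper species at C-11 (allylic transposition), are the likely losses.

The fallback uses a sulfone carbanion in place of the organometallic. It sets out from 15 and returns at 17.
- PhSO2Na in DMF gives the sulfone F17.
- n-BuLi in THF at −78 °C, then bromide 4, gives the coupled sulfone F18.
- Mg in MeOH removes the non-allylic sulfone to give 17.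

## Further compounds

F1 | step 14 | 2-[(3Z,7E,11S)-11-(hydroxymethyl)-4,8,16-trimethyl-12-methylideneheptadeca-3,7,15-trien-1-yl]-2-methyl-1,3-dioxolane | CC1(CC/C=C(/C)CC/C=C(\C)CC[C@H](CO)C(=C)CCC=C(C)C)OCCO1
F2 | step 14 | 2-[(3Z,7E,11S)-11-(iodomethyl)-4,8,16-trimethyl-12-methylideneheptadeca-3,7,15-trien-1-yl]-2-methyl-1,3-dioxolane | CC1(CC/C=C(/C)CC/C=C(\C)CC[C@H](CI)C(=C)CCC=C(C)C)OCCO1
F3 | step 14 | 2-[(3Z,7E,11R)-4,8,16-trimethyl-12-methylidene-11-(prop-2-en-1-yl)heptadeca-3,7,15-trien-1-yl]-2-methyl-1,3-dioxolane | CC1(CC/C=C(/C)CC/C=C(\C)CC[C@H](CC=C)C(=C)CCC=C(C)C)OCCO1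
F4 | step 14 | (5Z,9E,13R)-6,10,18-trimethyl-14-methylidene-13-(prop-2-en-1-yl)nonadeca-5,9,17-trien-2-one | CC(=O)CC/C=C(/C)CC/C=C(\C)CC[C@H](CC=C)C(=C)CCC=C(C)C
F5 | step 14 | (5Z,9E,13R)-6,10,18-trimethyl-14-methylidene-13-(prop-2-en-1-yl)nonadeca-1,5,9,17-tetraen-2-yl trifluoromethanesulfonate | C=C(OS(=O)(=O)C(F)(F)F)CC/C=C(/C)CC/C=C(\C)CC[C@H](CC=C)C(=C)CCC=C(C)C
F6 | step 14 | methyl (5Z,9E,13R)-6,10,18-trimethyl-2,14-dimethylidene-13-(prop-2-en-1-yl)nonadeca-5,9,17-trienoate | C=C(C(=O)OC)CC/C=C(/C)CC/C=C(\C)CC[C@H](CC=C)C(=C)CCC=C(C)C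
F7 | step 2 | (5Z)-9-bromo-10-hydroxy-6,10-dimethylundec-5-en-2-one (racemic at C-9) | CC(=O)CC/C=C(/C)CCC(Br)C(C)(C)O
F8 | step 2 | (5Z)-8-(3,3-dimethyloxiran-2-yl)-6-methyloct-5-en-2-one (racemic) | CC(=O)CC/C=C(/C)CCC1OC1(C)C
F9 | step 2 | (4Z)-4-methyl-8-oxonon-4-enal | CC(=O)CC/C=C(/C)CCC=O
F10 | step 2 | ethyl (2E,6Z)-2,6-dimethyl-10-oxoundeca-2,6-dienoate | CC(=O)CC/C=C(/C)CC/C=C(\C)C(=O)OCC
F11 | step 2 | ethyl (2E,6Z)-2,6-dimethyl-9-(2-methyl-1,3-dioxolan-2-yl)nona-2,6-dienoate | CC1(CC/C=C(/C)CC/C=C(\C)C(=O)OCC)OCCO1
F12 | step 6 | methyl 7-methyl-3-methylideneoct-6-enoate | C=C(CCC=C(C)C)CC(=O)OC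
F13 | step 6 | methyl 2-(hydroxymethyl)-7-methyl-3-methylideneoct-6-enoate (racemic) | C=C(CCC=C(C)C)C(CO)C(=O)OC
F14 | step 6 | 2-(6-methylhepta-1,5-dien-2-yl)propane-1,3-diol | C=C(CCC=C(C)C)C(CO)CO
F15 | step 6 | 3-hydroxy-2-(6-methylhepta-1,5-dien-2-yl)propyl acetate, acetate on the arm that becomes C-14 | C=C(CCC=C(C)C)[C@H](COC(C)=O)CO
F16 | step 6 | 3-[(4-methoxyphenyl)methoxy]-2-(6-methylhepta-1,5-dien-2-yl)propyl acetate, configuration as in 14 | C=C(CCC=C(C)C)[C@H](COC(C)=O)COCc1ccc(OC)cc1
F17 | step 9 | 1-methoxy-4-({[(2S)-7-methyl-3-methylidene-2-[(phenylsulfonyl)methyl]oct-6-en-1-yl]oxy}methyl)benzene | C=C(CCC=C(C)C)[C@H](CS(=O)(=O)c1ccccc1)COCc1ccc(OC)cc1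
F18 | step 9 | 17 bearing a phenylsulfonyl group on C-14 (either configuration at C-14) | CC1(CC/C=C(/C)CC/C=C(\C)CC(S(=O)(=O)c2ccccc2)[C@H](COCc2ccc(OC)cc2)C(=C)CCC=C(C)C)OCCO1
A1 | alternative 1 | open-chain C-3 aldehyde with a dimethyl phosphonate and CO2Me on C-4 (either configuration at C-4) | C=C(CCC=C(C)C)[C@@H](CC=O)CC/C(C)=C/CC/C(C)=C\CCC(C(=O)OC)P(=O)(OC)OC
A2 | alternative 2 | open-chain Baylis–Hillman acetate (C-3 OAc, C-4 methylidene ester) with a phenyl sulfone on C-6 (either configuration at C-3) | C=C(CCC=C(C)C)[C@@H](CC(OC(C)=O)C(=C)C(=O)OC)CC/C(C)=C/CC/C(C)=C\CS(=O)(=O)c1ccccc1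
A3 | alternative 2 | 25 bearing a phenylsulfonyl group on C-6 (either configuration at C-6) | C=C(CCC=C(C)C)[C@H]1C/C=C(/C(=O)OC)CC(S(=O)(=O)c2ccccc2)/C=C(/C)CC/C=C(\C)CC1
A4 | alternative 3 | achiral 14-membered enone, C-3 ketone with C-1=C-2 (E), C-7=C-8 (Z) and C-11=C-12 (E) | O=C1/C=C/CC/C(C)=C/CC/C(C)=C\CCC1
A5 | alternative 3 | 14-membered C-3 ketone carrying the side chain on C-1 (R) | C=C(CCC=C(C)C)[C@H]1CC(=O)CCC/C=C(/C)CC/C=C(\C)CC1
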